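**Retrosynthetic overview**
1. Gentiside I is the n-heneicosyl ester of 2,3-dihydroxybenzoic acid. The last operation only frees the phenol oxygens O2 and O3 from two acetyl groups.
2. Key disconnection: the C9–C10 bond of the C21 chain (counted from the ester oxygen) is cut homolytically into a 9-(aroyloxy)nonyl radical and a dodecyl radical. Each is traced back to a free carboxylic acid one carbon longer, and a crossed Kolbe electrolysis joins these two like-polarity carbons with loss of two CO2.
3. Enabling feature: C9 and C10 are unbranched CH2 groups of a heteroatom-free polymethylene chain, so both radicals are primary and unstabilised and should couple rather than be oxidised further. The only ring, the benzene ring, sits nine CH2 groups away and is electron-poor as its O2,O3-diacetate with the C1 ester carbonyl, so the anode should leave it alone.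
4. The C10 partner arises by forming the C1–O ester bond: pKa-selective alkylation of the 2,3-dihydroxybenzoate carboxylate with 10-bromodecanoic acid, then acetylation of the catechol. The C13 partner, tridecanoic acid, is bought.
5. No ring is formed anywhere in the route; the benzene ring comes with the starting material.

Key step: step 3

Remark on the chemistry: the target has no stereocentre and no stereogenic double bond. It is achiral, so no stereocontrol is needed and the SMILES carry no stereodescriptors.

**Step 1**
Reactants: 1 pyrocatechuic acid (2,3-dihydroxybenzoic acid); 2 bromo acid (10-bromodecanoic acid)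
Product: 4 ester acid 10-[(2,3-dihydroxybenzoyl)oxy]decanoic acid, via potassium 2,3-dihydroxybenzoate 3 (not isolated)
Conditions: 1 (1.3 equiv), KHCO3 (1.0 equiv per 1), DMF, rt until gas evolution ends; then 2 (1.0 equiv), NaI (10 mol %), 65–70 °C, Ar
Reagents that add atoms: none
Why: SN2 alkylation of a carboxylate (alkylative esterification, iodide-assisted): with one equivalent of base only the much more acidic, internally hydrogen-bonded salicylate-type carboxyl of 1 (pKa about 3) is ionised, while the alkanoic carboxyl of 2 (pKa about 5) and both phenols stay protonated and should not compete as nucleophiles.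

**Step 2**
Reactants: 4 ester acid 10-[(2,3-dihydroxybenzoyl)oxy]decanoic acid
Product: 6 diacetate acid 10-{[2,3-bis(acetyloxy)benzoyl]oxy}decanoic acid, via mixed acetic anhydride 5 (not isolated)
Conditions: Ac2O (3.5 equiv), pyridine (5 equiv), CH2Cl2, 0 °C to rt; then ice-water, 30 min; 1 M HCl wash
Reagents that add atoms: acetic anhydride CC(=O)OC(C)=O
Why: Pyridine-promoted O-acetylation of phenols as routinely done on phenolic acids, in which the alkanoic carboxyl is carried transiently as mixed anhydride 5 that pyridine/water should cleave at its acetyl carbonyl during the quench while the aryl acetates remain.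

**Step 3**
Reactants: 6 diacetate acid 10-{[2,3-bis(acetyloxy)benzoyl]oxy}decanoic acid; 7 tridecanoic acid
Product: 10 heneicosyl 2,3-bis(acetyloxy)benzoate, via dodecyl radical 8 (not isolated), via 9-(aroyloxy)nonyl radical 9 (not isolated)
Conditions: 7 (6 equiv) pre-neutralised with NaOMe (5 mol % of total acid), then 6 (1 equiv), MeOH, undivided cell, Pt(+)|Pt(−), constant current 0.25–0.3 A cm−2, 45–50 °C, polarity reversed periodically, ca. 1.2 F per mol of acid, stopped while the solution is still acidic
Reagents that add atoms: none
Why: Crossed Kolbe electrolysis: both carboxylates are oxidised by one electron at the platinum anode, the acyloxy radicals lose CO2, and radicals 8 and 9, generated side by side at high concentration in the anode layer, combine to form the C9–C10 bond while the carboxyl protons are reduced to H2 at the cathode. The closest known reaction type is the mixed Kolbe coupling of a fatty acid with an ω-acyloxy or half-ester alkanoic acid, the classical entry to long unbranched chains. No ring is closed and no stereocentre is created, so neither a mode of closure nor a controlling element is required. Three selectivities are needed: coupling instead of a second electron transfer (Hofer–Moest pathway) is secured because both radical carbons are primary CH2 groups without α-heteroatom or π-donor; cross-coupling of the valuable partner is secured statistically by the excess of cheap 7, whose hydrocarbon dimer elutes with hexane well ahead of the ester; and carboxylate oxidation instead of arene oxidation is secured by the two acetoxy groups and the ester carbonyl, which make the benzene ring electron-poor. The aryl acetates and the alkyl benzoate should survive because the medium remains an RCO2H/RCO2− buffer in which the cathode only converts acid into carboxylate, so methoxide cannot build up before the electrolysis is stopped.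

**Step 4**
Reactants: 10 heneicosyl 2,3-bis(acetyloxy)benzoate
Product: 11 Gentiside I (heneicosyl 2,3-dihydroxybenzoate)
Conditions: pyrrolidine (4 equiv), degassed CH2Cl2, 0 °C to rt, Ar; 1 M HCl wash
Reagents that add atoms: none
Why: Chemoselective aminolysis of aryl acetates: the phenoxide leaving groups make both acetates far more reactive toward the secondary amine than the alkyl benzoate, which has a poor alkoxide leaving group and a carbonyl deactivated once the ortho phenol is free, and exclusion of air should keep the catechol from oxidising.

**Compound list**
1 | 2,3-dihydroxybenzoic acid | O=C(O)c1cccc(O)c1O | starting material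
2 | 10-bromodecanoic acid | OC(=O)CCCCCCCCCBr | starting material
3 | potassium 2,3-dihydroxybenzoate | [K+].[O-]C(=O)c1cccc(O)c1O | intermediate
4 | 10-[(2,3-dihydroxybenzoyl)oxy]decanoic acid | OC(=O)CCCCCCCCCOC(=O)c1cccc(O)c1O | intermediate
5 | acetic 10-{[2,3-bis(acetyloxy)benzoyl]oxy}decanoic anhydride | CC(=O)OC(=O)CCCCCCCCCOC(=O)c1cccc(OC(C)=O)c1OC(C)=O | intermediate
6 | 10-{[2,3-bis(acetyloxy)benzoyl]oxy}decanoic acid | OC(=O)CCCCCCCCCOC(=O)c1cccc(OC(C)=O)c1OC(C)=O | intermediate
7 | tridecanoic acid | CCCCCCCCCCCCC(=O)O | starting material
8 | dodecyl radical | CCCCCCCCCCC[CH2] | intermediate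
9 | 9-{[2,3-bis(acetyloxy)benzoyl]oxy}nonyl radical | [CH2]CCCCCCCCOC(=O)c1cccc(OC(C)=O)c1OC(C)=O | intermediate
10 | heneicosyl 2,3-bis(acetyloxy)benzoate | CCCCCCCCCCCCCCCCCCCCCOC(=O)c1cccc(OC(C)=O)c1OC(C)=O | intermediate
11 | Gentiside I, heneicosyl 2,3-dihydroxybenzoate | CCCCCCCCCCCCCCCCCCCCCOC(=O)c1cccc(O)c1O | target

Total step count: 4
Longest linear sequence: 4 steps (1 → 4 → 6 → 10 → 11)

**Steps most likely to fail**

Step 3. Statistical homocoupling could cut the throughput of the valuable partner. A waxy film could passivate the anode. An acetyl group could be lost by methanolysis in the cathode layer, after which the freed phenol would be oxidised at the anode.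
Fallback, from 6 back to 10: the radical–radical union is replaced by a nickel-catalysed decarboxylative alkyl–alkyl cross-coupling of Negishi type. It has only one radical partner and needs neither an anode nor methanol. Compound 6 is condensed with N-hydroxyphthalimide (DIC, CH2Cl2, rt) to 1,3-dioxoisoindolin-2-yl 10-{[2,3-bis(acetyloxy)benzoyl]oxy}decanoate F1. Commercial dodecylmagnesium bromide and ZnCl2 (THF, 0 °C to rt) give didodecylzinc F2. F1 and F2 are then joined with NiCl2·glyme and 4,4′-di-tert-butyl-2,2′-bipyridine in THF/DMF at rt, which should form the same C9–C10 bond and deliver 10.

Step 1. Proton exchange between the two carboxyl groups could allow self-alkylation of the bromo acid. The SN2 reaction of the weakly nucleophilic, hydrogen-bonded carboxylate could be sluggish. Prolonged heating could lead to phenol O-alkylation.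
Fallback, from 1 back to 6: the second carboxyl group is kept masked as a terminal alkene until the ester is in place. Compound 1 is alkylated (KHCO3, DMF, 65 °C) with commercial 11-bromoundec-1-ene to undec-10-en-1-yl 2,3-dihydroxybenzoate F3. Acetylation (Ac2O, pyridine, CH2Cl2) gives undec-10-en-1-yl 2,3-bis(acetyloxy)benzoate F4. Oxidative cleavage of the terminal alkene (RuCl3 cat., NaIO4, MeCN/EtOAc/H2O, rt), which the electron-poor ring should tolerate, gives 6.

Step 4. Aminolysis of the long-chain ester could compete with acetate cleavage. The hindered 2-acetate could be released incompletely. The liberated catechol could be oxidised by air under basic conditions.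
Fallback, from 10 back to 11: selectivity is given up and the ester is rebuilt under neutral conditions without protecting groups. Compound 10 is fully saponified (KOH, aq. EtOH, reflux, Ar) to heneicosan-1-ol F5. F5 is then esterified with 1 by a chemoselective Mitsunobu reaction (PPh3, DIAD, THF, 0 °C to rt), in which the strongly acidic carboxyl should react ahead of the phenols, to give 11.

**Further compounds**
F1 | step 3 | 1,3-dioxoisoindolin-2-yl 10-{[2,3-bis(acetyloxy)benzoyl]oxy}decanoate | O=C(CCCCCCCCCOC(=O)c1cccc(OC(C)=O)c1OC(C)=O)ON1C(=O)c2ccccc2C1=O
F2 | step 3 | didodecylzinc | CCCCCCCCCCCC[Zn]CCCCCCCCCCCC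
F3 | step 1 | undec-10-en-1-yl 2,3-dihydroxybenzoate | C=CCCCCCCCCCOC(=O)c1cccc(O)c1O
F4 | step 1 | undec-10-en-1-yl 2,3-bis(acetyloxy)benzoate | C=CCCCCCCCCCOC(=O)c1cccc(OC(C)=O)c1OC(C)=O
F5 | step 4 | heneicosan-1-ol | CCCCCCCCCCCCCCCCCCCCCO
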